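Readings and results were computed on assumed constants; the scatter is artificial.

Start from the earlier runs and ask what sets their pace.

| setting | spring | autumn | dawn | ash | alder | larch | cedar | birch |
|---|---|---|---|---|---|---|---|---|
| starting material | 0.0059 M | 0.016 M | 0.043 M | 0.030 M | 0.060 M | 0.0050 M | 0.040 M | 0.020 M |
| gas phase | 1.3 mM (held) | 1.3 mM (held) | 1.3 mM (held) | 1.3 mM (held) | 1.3 mM (held) | 1.3 mM (held) | 1.3 mM (held) | 1.3 mM (held) |
| remark | run made earlier | run made earlier | run made earlier |  |  |  |  |  |
| time |  |  |  | 30 min | 30 min | 30 min | 30 min | 30 min |

- spring (time / min: target / %): 6.00: 13.9; 12.0: 26.8; 20.0: 36.1; 25.0: 42.2; 30.0: 43.2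
- autumn (time / min: target / %): 6.00: 7.7; 12.0: 14.0; 20.0: 25.4; 25.0: 27.9; 30.0: 34.4
- dawn (time / min: target / %): 2.50: 1.6; 5.00: 1.9; 8.00: 6.0; 15.0: 8.8; 30.0: 17.1

(standard deviation of a reading: 1 percentage point)

- the flasks put in order of amount of target, in percent of the starting material charged, best first, at 30 min (ash / alder / larch / cedar / birch)
- the same order at 2.0 h (ash / alder / larch / cedar / birch)
- the amount of target, in percent of the starting material charged of the flask you put first, at 30 min
- the amount of target, in percent of the starting material charged of the flask you put last, at 30 min

- the numbers in the tables scatter with a standard deviation of 1 percentage point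
- at the start none of the gas phase is in solution

Turn the percentages into amounts. The dawn run made target at 0.245 mM min⁻¹ on average over 30.0 min. The autumn run made it at 0.183 mM min⁻¹. Dawn's charge was 2.69 times autumn's, yet its rate rose by a factor of just 1.34. That is an order of about 0.293 in starting material. So treat the gas as the limiting reagent, and keep its ledger.

Call the dawn figure the gas allowance: the target concentration gained per minute, on average, in a flask charged as heavily as dawn. It is a reading, with the scatter of 1 percentage point in its percentage.

Enter the income first: over 30 min the allowance pays for 7.35 mM of target. Now enter alder. Its charge of 0.060 M is more than that income, so reckon it at 12.3 %. Enter larch next. Its charge of 0.0050 M is less than the income, so the allowance gives no figure for larch. Take the spring run as its guide. Spring gained just 1 point between 25.0 min and 30.0 min, and stood at 43.2 %. Count larch at about that.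

Percent target at 30.0 min falls as charge rises in the earlier runs. So rank by charge, smallest first. The readings stop at 30.0 min, so leave 2.0 h unranked.

The forecast gives larch > birch > ash > cedar > alder at 30 min and birch > ash > cedar > larch > alder at 2.0 h, with larch at 47 % and alder at 13 %, both above my figures, and says the levelling “points to a gas-supply ceiling”.

The flask gives larch > birch > ash > cedar > alder at 30 min and cedar > ash > alder > birch > larch at 2.0 h.

    gas phase ⇌ dissolved gas, rate k1*(csat - [dissolved gas]) (kL = 0.00475 s⁻¹)
    target ⇌ isomer of the product (K = 0.210, k = 9.69 × 10⁻⁴ s⁻¹)
    dissolved gas + target → over-reaction product (k = 0.467 M⁻¹ s⁻¹)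
    starting material + dissolved gas → target (k = 1.14 M⁻¹ s⁻¹)
    dissolved gas + target → over-reacted product (k = 0.0831 M⁻¹ s⁻¹)

Larch holds 44.5 % and alder 13.4 %, against my 12.3 % for alder. In alder at 30.0 min, dissolved gas stands at 9.31 × 10⁻⁵ M, far below its saturation of 1.3 mM. Use the gas allowance once more, on the same alder flask read at 50 min. It pays for 20.4 % of the charge, and that flask holds 21.0 % of target.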